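Read the constants first, and read those of the equilibrium between catalyst and dormant form as a clock you can set before anything has reacted.

starting material 0.0020 M; reagent 1.90 mM; catalyst 2.0 µM

    starting material + reagent + catalyst → target + catalyst, rate k1*[starting material]*[reagent]*[catalyst]/(1 + ([starting material]/sat1)) (sat1 = 3.4 mM, k1 = 2.2 × 10⁸ /M²/s)
    catalyst ⇌ dormant form (K2 = 13, k2 = 0.51 /s)
    starting material + reagent → uncatalysed product (k3 = 61 /M/s)

- the form that holds most of the catalyst when 30% of the starting material are converted (catalyst / dormant form)
- its share of the catalyst then

**The clock.** The catalyst leaves the catalysed step as it entered it, so you may let its share relax from the full charge towards the equilibrium share 7.14% at the rate 0.549 /s, the forward and back constants added. That share falls to half at 1.41 s, and this crossover time, the moment at which the dormant form, an off-cycle form, overtakes the catalyst, is what you carry. In this flask the mark at 30% and a later mark at 70.0% can end on opposite sides of it, so the question becomes when the mark falls.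

**The mean.** To time it, I replace the curves by their means. The mark needs 0.600 mM of starting material gone by both routes, so I take the midpoint levels, 1.70 mM of starting material and 1.60 mM of reagent, with a saturation factor of 0.667. With the catalyst wholly active the mark comes at 0.623 s, when the share is 73.1%. The mean share 86.6% then moves the mark to 0.701 s, where I commit to catalyst at 70.3%.

**The error.** The exact integral of the reactant product makes that time longer by 3.43%, whereas the crossover time is twice my mark, so the choice of form survives the averaging.

**The forecast.** The forecast gives catalyst at 69%, on the ground that “equilibrium is not reached”.

**The flask.** This flask reaches the mark at 0.743 s, against my 0.701 s, with catalyst holding 68.9% and the dormant form 31.1%, so the mark stands earlier than the crossover time by a factor of 1.90. Just past that crossover, at 1.50 s, the same flask holds 47.9% as catalyst and 52.1% as dormant form, and its mark at 70.0% comes far beyond it, at 8.91 s, where the clock puts 92.2% in the dormant form and the rate stands at 0.023 of its value at the first mark.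

Its constants are made up; the rest is arithmetic.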